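The earlier runs and the new flask are calculated on assumed constants; scatter was added.

| setting | red | grey | eta | theta |
|---|---|---|---|---|
| X | 0.050 M | 0.050 M | 0.050 M | 0.050 M |
| J | 1.9 mM | 1.9 mM | 1.9 mM | 0.50 mM |
| Q | 1.1 mM | 3.2 mM | 1.6 mM | 1.6 mM |
| remark | run made earlier | run made earlier |  |  |
| time |  |  | 30 h | 30 h |

| run | time / h | Z / % |
|---|---|---|
| red | 2.00 | 6.4 |
| red | 4.00 | 10.6 |
| red | 5.00 | 12.6 |
| red | 8.00 | 19.6 |
| red | 10.0 | 23.6 |
| grey | 0.833 | 2.0 |
| grey | 1.33 | 2.6 |
| grey | 2.50 | 3.3 |
| grey | 4.00 | 5.9 |
| grey | 6.00 | 5.9 |
| grey | 10.0 | 10.9 |

(scatter of a reading: 0.5 percentage points)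

- the average divides the monomer in chains by the number of chains begun, living and dead together
- the numbers in the tables scatter with a standard deviation of 0.5 percentage points
- the earlier runs do not show the number of chains; that part of a forecast is a guess
- no earlier run changes the charge of J; that part of a forecast is a guess

* which of the two ends with the longer chains by the average number of monomer units in a chain (chains begun, living or dead) ("neither" if they lie within 10%) (eta / theta / neither)
* average number of monomer units in a chain (chains begun, living or dead) at the end, eta
* average number of monomer units in a chain (chains begun, living or dead) at the end, theta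

The red run, with 1.1 mM of Q, turned 23.6% of its X into Z in 10.0 h, and the grey run, with 3.2 mM of Q and the same J, turned 10.9% in 10.0 h. Read as a pseudo-first-order loss of X, these last readings give slopes of 0.0269 h⁻¹ for red and 0.0115 h⁻¹ for grey, so the run with more Q lost X more slowly.

Two views explain this. The forecaster treats Q as a brake on chains that every J starts: “so I guess rate ∝ J/Q and one chain per J”. The forecast is therefore 11.5 units for eta and 14.5 for theta, with theta longer.

I read Q differently: it takes J away, one for one, before J can begin a chain. The grey run then has fewer chains, and each chain grows as fast as in red. The red run must hold between 0.800 mM of chains, the J in excess of its Q, and 1.9 mM, the whole charge. I take the middle, 1.35 mM. Dividing the X lost per hour at the charge by these chains gives 0.997 h⁻¹. Call this the growth speed of a chain: the units one chain adds per hour at the charged X.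

Length then follows time, not the number of chains. Over 30 h a chain reaches up to 29.9 units, and fewer as X thins. For eta I hold slope times Q as in red, which gives a slope of 0.0185 h⁻¹ and a length of 23.0. Theta has at most 0.50 mM of chains, so its X thins less and its length lies nearer 29.9.

The flasks give 27.9 units for eta and 35.2 for theta, so theta is longer.

    X + J → E + Z (k = 0.500 M⁻¹ min⁻¹)
    X + E → Z + E, rate k2*[E]*[X] (k = 0.410 M⁻¹ min⁻¹)
    2 X → L (k = 1.40 × 10⁻⁵ M⁻¹ min⁻¹)
    J + Q → D (k = 33.0 M⁻¹ min⁻¹)

In theta, J was down to 0% of its charge by 15.0 h, having split into 1.73 × 10⁻⁴ M of E and 3.27 × 10⁻⁴ M of D. While that E stood unchanged up to 30.0 h, X went on to Z, reaching 12.2%, and the growth speed over 30 h gives 29.9 against the 35.2 found. One chain per J is right as far as D stays near zero, but theta held more D than E. A neighbour of theta, the same flask with 0.0027 M of Q, ended with less E and less Z, 8.37%, and the growth speed again gives 29.9, where its length is 36.1.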